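**Plan**

- Retrosynthesis (isoflavanone numbering O1, C2, C3, C4, C4a–C8a; ring B primed): the three O‑allyl groups come off last; the pyranone ring is cut at C3–C4; the O1–C2 ether is cut to a salicylaldehyde and an α‑bromoketone; the C5'–C(CH3)2 bond is cut by a retro‑Claisen to an aryl prenyl ether.
- Enabling feature: in the ring O1–C2–C3–C4–C4a–C8a the C4 ketone is bonded directly to the tertiary carbinol C3 (an α‑ketol). C4 can therefore arrive as an acyl anion equivalent (a ring‑A aldehyde) and C3 as an aryl ketone held in reach by the O1–C2 tether.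
- Forward order: ring B is dressed first (O‑prenylation, aromatic Claisen, O‑allylation, α‑bromination); ring A is protected; the two are joined through O1–C2; the pyranone ring is closed last by C3–C4 bond formation.
- Stereochemistry: C3 (R), the only stereocentre, is set in the ring closure by a chiral triazolylidene catalyst. It is quaternary and no later step can epimerise it.

Key step: step 7

The aminoindanol‑derived triazolium salt is used as the enantiomer that delivers (R)‑12. The sense of induction is not certain for this substrate, so it would be established on the first run; both antipodes are equally available.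

**Step 1**
Reactants: 1 1-(4-hydroxy-2-methoxyphenyl)ethan-1-one; 2 1-bromo-3-methylbut-2-ene (prenyl bromide)
Product: 3 1-{2-methoxy-4-[(3-methylbut-2-en-1-yl)oxy]phenyl}ethan-1-one
Conditions: K2CO3, acetone, reflux
Reagents that add atoms: prenyl bromide (2), CC(C)=CCBr
Why: Williamson ether synthesis; SN2 attack of the phenoxide on the primary allylic bromide should give the O‑prenyl ether cleanly.

**Step 2**
Reactants: 3 1-{2-methoxy-4-[(3-methylbut-2-en-1-yl)oxy]phenyl}ethan-1-one
Product: 4 1-[4-hydroxy-2-methoxy-5-(2-methylbut-3-en-2-yl)phenyl]ethan-1-one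
Conditions: EtOH/H2O (4:1), 130 °C, sealed tube
Reagents that add atoms: none
Why: aromatic Claisen rearrangement ([3,3] shift with allyl inversion, then rearomatisation) turns the O‑prenyl group into the C‑bound 1,1‑dimethylallyl group; C5 is the open ortho position, C3 is flanked by two oxygen substituents and should not accept a quaternary carbon, the para position is blocked by the acetyl group, and the aqueous medium should let the shift run below the temperature at which the abnormal Claisen pathway sets in.

**Step 3**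
Reactants: 4 1-[4-hydroxy-2-methoxy-5-(2-methylbut-3-en-2-yl)phenyl]ethan-1-one; 5 3-bromoprop-1-ene (allyl bromide)
Product: 6 1-[2-methoxy-5-(2-methylbut-3-en-2-yl)-4-(prop-2-en-1-yloxy)phenyl]ethan-1-one
Conditions: K2CO3, DMF, 50 °C
Reagents that add atoms: allyl bromide (5), C=CCBr
Why: Williamson ether synthesis; the allyl ether should survive silylation, NBS, carbonate, amine base and carbene, and is removable at the end under neutral Pd(0) conditions.

**Step 4**
Reactants: 6 1-[2-methoxy-5-(2-methylbut-3-en-2-yl)-4-(prop-2-en-1-yloxy)phenyl]ethan-1-one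
Product: 8 2-bromo-1-[2-methoxy-5-(2-methylbut-3-en-2-yl)-4-(prop-2-en-1-yloxy)phenyl]ethan-1-one, via trimethylsilyl enol ether 7 (not isolated)
Conditions: TMSOTf, Et3N, CH2Cl2, 0 °C; ammonium salt removed; then NBS, THF, −78 to 0 °C
Reagents that add atoms: N-bromosuccinimide, O=C1CCC(=O)N1Br; trimethylsilyl trifluoromethanesulfonate, C[Si](C)(C)OS(=O)(=O)C(F)(F)F (its silyl group stays only in 7)
Why: soft enolisation of the methyl ketone followed by electrophilic bromination of the silyl enol ether; the enol ether is far more nucleophilic than the two monosubstituted alkenes and the alkoxyarene, so one equivalent of NBS at low temperature should brominate only the α‑carbon.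

**Step 5**
Reactants: 9 2,4,6-trihydroxybenzaldehyde; 5 3-bromoprop-1-ene (allyl bromide, 2.1 equiv)
Product: 10 2-hydroxy-4,6-bis(prop-2-en-1-yloxy)benzaldehyde
Conditions: K2CO3 (2.2 equiv), DMF, 0 °C to rt
Reagents that add atoms: allyl bromide (5), C=CCBr
Why: Williamson ether synthesis; the 4‑OH and one ortho‑OH should react, while the remaining ortho‑OH is held in a hydrogen bond to the formyl oxygen and stays free, as in the usual partial alkylation of this aldehyde.

**Step 6**
Reactants: 10 2-hydroxy-4,6-bis(prop-2-en-1-yloxy)benzaldehyde; 8 2-bromo-1-[2-methoxy-5-(2-methylbut-3-en-2-yl)-4-(prop-2-en-1-yloxy)phenyl]ethan-1-one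
Product: 11 2-{2-[2-methoxy-5-(2-methylbut-3-en-2-yl)-4-(prop-2-en-1-yloxy)phenyl]-2-oxoethoxy}-4,6-bis(prop-2-en-1-yloxy)benzaldehyde
Conditions: K2CO3, acetone, rt
Reagents that add atoms: none
Why: Williamson ether synthesis by SN2 displacement of the reactive phenacyl bromide; a weak heterogeneous base at room temperature is chosen so that the keto‑aldehyde should not go on to intramolecular aldol condensation.

**Step 7**
Reactants: 11 2-{2-[2-methoxy-5-(2-methylbut-3-en-2-yl)-4-(prop-2-en-1-yloxy)phenyl]-2-oxoethoxy}-4,6-bis(prop-2-en-1-yloxy)benzaldehyde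
Product: 12 (3R)-3-hydroxy-3-[2-methoxy-5-(2-methylbut-3-en-2-yl)-4-(prop-2-en-1-yloxy)phenyl]-5,7-bis(prop-2-en-1-yloxy)-2,3-dihydro-4H-chromen-4-one
Conditions: cis‑aminoindanol‑derived N‑C6F5 triazolium tetrafluoroborate (15 mol %; antipode chosen to give (R)‑12), i‑Pr2NEt (15 mol %), toluene, 25 °C, Ar
Reagents that add atoms: none
Why: The base frees the triazolylidene, which adds to the aldehyde carbon; proton transfer gives the nucleophilic hydroxy‑enamine (an acyl anion equivalent), this carbon attacks the tethered aryl ketone, and proton transfer with loss of the carbene leaves the C4 ketone next to the new C3 carbinol. The closest known reaction type is the carbene‑catalysed enantioselective intramolecular crossed aldehyde–ketone benzoin reaction of 2-(2-oxoalkoxy)benzaldehydes to 3‑hydroxychroman‑4‑ones. The pyranone ring closes in the 6‑exo‑trig mode by formation of the C3–C4 bond. The configuration at C3 is set by the catalyst: the indane wall of the bound carbene shields one face of the hydroxy‑enamine, the ketone is oriented by a hydrogen bond from the enamine OH to its oxygen with its aryl group turned away from the catalyst, so one enantiotopic face of the ketone should be attacked. The step needs chemoselectivity for the carbene pathway over base‑mediated aldol closure of the enolisable O–CH2–C(=O) unit onto the aldehyde (five‑membered ring); the weak amine base, sufficient because the N‑pentafluorophenyl triazolium is acidic, and the non‑polar solvent should secure it, and cross‑selectivity is built in because only the aldehyde can form the acyl anion equivalent and only the ketone remains as acceptor.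

**Step 8**
Reactants: 12 (3R)-3-hydroxy-3-[2-methoxy-5-(2-methylbut-3-en-2-yl)-4-(prop-2-en-1-yloxy)phenyl]-5,7-bis(prop-2-en-1-yloxy)-2,3-dihydro-4H-chromen-4-one
Product: 13 (3R)-3,5,7-trihydroxy-3-[4-hydroxy-2-methoxy-5-(2-methylbut-3-en-2-yl)phenyl]-2,3-dihydro-4H-chromen-4-one
Conditions: Pd(PPh3)4 (5 mol %), morpholine (excess), degassed THF, rt
Reagents that add atoms: none
Why: Tsuji–Trost deallylation; Pd(0) ionises each aryl allyl ether to a π‑allyl complex and a phenoxide and morpholine traps the allyl group, under neutral conditions that should leave the tertiary ketol, the quaternary C3 and the leaving‑group‑free 1,1‑dimethylallyl alkene untouched.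

**Compound list**

1 | 1-(4-hydroxy-2-methoxyphenyl)ethan-1-one | CC(=O)c1ccc(O)cc1OC | starting material
2 | 1-bromo-3-methylbut-2-ene (prenyl bromide) | CC(C)=CCBr | starting material
3 | 1-{2-methoxy-4-[(3-methylbut-2-en-1-yl)oxy]phenyl}ethan-1-one | CC(=O)c1ccc(OCC=C(C)C)cc1OC | intermediate
4 | 1-[4-hydroxy-2-methoxy-5-(2-methylbut-3-en-2-yl)phenyl]ethan-1-one | C=CC(C)(C)c1cc(C(C)=O)c(OC)cc1O | intermediate
5 | 3-bromoprop-1-ene (allyl bromide) | C=CCBr | starting material
6 | 1-[2-methoxy-5-(2-methylbut-3-en-2-yl)-4-(prop-2-en-1-yloxy)phenyl]ethan-1-one | C=CC(C)(C)c1cc(C(C)=O)c(OC)cc1OCC=C | intermediate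
7 | ({1-[2-methoxy-5-(2-methylbut-3-en-2-yl)-4-(prop-2-en-1-yloxy)phenyl]ethenyl}oxy)trimethylsilane | C=CC(C)(C)c1cc(C(=C)O[Si](C)(C)C)c(OC)cc1OCC=C | intermediate
8 | 2-bromo-1-[2-methoxy-5-(2-methylbut-3-en-2-yl)-4-(prop-2-en-1-yloxy)phenyl]ethan-1-one | C=CC(C)(C)c1cc(C(=O)CBr)c(OC)cc1OCC=C | intermediate
9 | 2,4,6-trihydroxybenzaldehyde | O=Cc1c(O)cc(O)cc1O | starting material
10 | 2-hydroxy-4,6-bis(prop-2-en-1-yloxy)benzaldehyde | O=Cc1c(O)cc(OCC=C)cc1OCC=C | intermediate
11 | 2-{2-[2-methoxy-5-(2-methylbut-3-en-2-yl)-4-(prop-2-en-1-yloxy)phenyl]-2-oxoethoxy}-4,6-bis(prop-2-en-1-yloxy)benzaldehyde | C=CC(C)(C)c1cc(C(=O)COc2cc(OCC=C)cc(OCC=C)c2C=O)c(OC)cc1OCC=C | intermediate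
12 | (3R)-3-hydroxy-3-[2-methoxy-5-(2-methylbut-3-en-2-yl)-4-(prop-2-en-1-yloxy)phenyl]-5,7-bis(prop-2-en-1-yloxy)-2,3-dihydro-4H-chromen-4-one | C=CC(C)(C)c1cc([C@@]2(O)COc3cc(OCC=C)cc(OCC=C)c3C2=O)c(OC)cc1OCC=C | intermediate
13 | (3R)-3,5,7-trihydroxy-3-[4-hydroxy-2-methoxy-5-(2-methylbut-3-en-2-yl)phenyl]-2,3-dihydro-4H-chromen-4-one | C=CC(C)(C)c1cc([C@@]2(O)COc3cc(O)cc(O)c3C2=O)c(OC)cc1O | target

**Step count**

Total steps: 8. Longest linear sequence: 7 (steps 1, 2, 3, 4, 6, 7, 8).

**Steps most likely to fail**

Step 7. The aldehyde carries two ortho oxygen substituents and is electron‑rich, so carbene addition and formation of the acyl anion equivalent may be slow. Base‑mediated aldol closure and dehydration could then take over, or facial selectivity at the ortho‑substituted aryl ketone could be poor. The fallback sets out from 11 and drops carbene catalysis. SmI2 (THF, −78 °C) should effect ketyl–carbonyl (pinacol) cyclisation to racemic 3-[2-methoxy-5-(2-methylbut-3-en-2-yl)-4-(prop-2-en-1-yloxy)phenyl]-5,7-bis(prop-2-en-1-yloxy)-3,4-dihydro-2H-chromene-3,4-diol F1. IBX in DMSO should then oxidise only the secondary benzylic C4 carbinol to give the racemic ketol rac-3-hydroxy-3-[2-methoxy-5-(2-methylbut-3-en-2-yl)-4-(prop-2-en-1-yloxy)phenyl]-5,7-bis(prop-2-en-1-yloxy)-2,3-dihydro-4H-chromen-4-one F2. Preparative chromatography on a chiral phase would separate the (3S)-enantiomer of 12 F3 and return the route at 12.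

Step 2. The free ortho‑(1,1‑dimethylallyl)phenol may rearrange further (abnormal Claisen) or cyclise onto its own alkene, and some migration to C3 cannot be excluded. The fallback sets out from 1 and builds the aryl–C(CH3)2 bond by cross‑coupling. NBS in MeCN at 0 °C should brominate C5 (ortho to OH, para to OMe) to give 1-(5-bromo-4-hydroxy-2-methoxyphenyl)ethan-1-one F4. A γ‑selective (branched) Suzuki–Miyaura coupling with prenylboronic acid pinacol ester under Pd/bulky phosphine catalysis (K3PO4, THF/H2O) should then give 4, where the route is rejoined.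

Step 6. The hydrogen‑bonded, doubly ortho‑substituted phenoxide may alkylate slowly, and the keto‑aldehyde formed may undergo intramolecular aldol condensation (Rap–Stoermer closure) under the basic conditions. The fallback sets out from 8 and carries the ketone at the alcohol oxidation level through the etherification. NaBH4 in MeOH at 0 °C should give 2-bromo-1-[2-methoxy-5-(2-methylbut-3-en-2-yl)-4-(prop-2-en-1-yloxy)phenyl]ethan-1-ol F5. With 10 and K2CO3 in DMF at 60 °C this should close to 2-[2-methoxy-5-(2-methylbut-3-en-2-yl)-4-(prop-2-en-1-yloxy)phenyl]oxirane F6 in the flask, which the phenoxide opens at the CH2 terminus to give 2-{2-hydroxy-2-[2-methoxy-5-(2-methylbut-3-en-2-yl)-4-(prop-2-en-1-yloxy)phenyl]ethoxy}-4,6-bis(prop-2-en-1-yloxy)benzaldehyde F7. This alcohol cannot enolise, and Dess–Martin periodinane (CH2Cl2, NaHCO3) should oxidise it to 11.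

**Further compounds**

F1 | step 7 | rac-3-[2-methoxy-5-(2-methylbut-3-en-2-yl)-4-(prop-2-en-1-yloxy)phenyl]-5,7-bis(prop-2-en-1-yloxy)-3,4-dihydro-2H-chromene-3,4-diol (racemic, configuration at C4 not material) | C=CC(C)(C)c1cc(C2(O)COc3cc(OCC=C)cc(OCC=C)c3C2O)c(OC)cc1OCC=C
F2 | step 7 | rac-3-hydroxy-3-[2-methoxy-5-(2-methylbut-3-en-2-yl)-4-(prop-2-en-1-yloxy)phenyl]-5,7-bis(prop-2-en-1-yloxy)-2,3-dihydro-4H-chromen-4-one (racemate) | C=CC(C)(C)c1cc(C2(O)COc3cc(OCC=C)cc(OCC=C)c3C2=O)c(OC)cc1OCC=C
F3 | step 7 | (3S)-enantiomer of 12 | C=CC(C)(C)c1cc([C@]2(O)COc3cc(OCC=C)cc(OCC=C)c3C2=O)c(OC)cc1OCC=C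
F4 | step 2 | 1-(5-bromo-4-hydroxy-2-methoxyphenyl)ethan-1-one | CC(=O)c1cc(Br)c(O)cc1OC
F5 | step 6 | 2-bromo-1-[2-methoxy-5-(2-methylbut-3-en-2-yl)-4-(prop-2-en-1-yloxy)phenyl]ethan-1-ol (racemic) | C=CC(C)(C)c1cc(C(O)CBr)c(OC)cc1OCC=C
F6 | step 6 | 2-[2-methoxy-5-(2-methylbut-3-en-2-yl)-4-(prop-2-en-1-yloxy)phenyl]oxirane (racemic) | C=CC(C)(C)c1cc(C2CO2)c(OC)cc1OCC=C
F7 | step 6 | 2-{2-hydroxy-2-[2-methoxy-5-(2-methylbut-3-en-2-yl)-4-(prop-2-en-1-yloxy)phenyl]ethoxy}-4,6-bis(prop-2-en-1-yloxy)benzaldehyde (racemic) | C=CC(C)(C)c1cc(C(O)COc2cc(OCC=C)cc(OCC=C)c2C=O)c(OC)cc1OCC=C
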